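The earlier runs and the new flask stem from a simulated flask for substances that don't exist; noise was put on by code.

Run gamma in slow motion and watch the partner; the four set-ups below carry gamma's charge and differ in vessel.

| flask | left-handed substrate | right-handed substrate | partner | free catalyst | impurity | remark | time |
|---|---|---|---|---|---|---|---|
| gamma | 0.50 M | 0.50 M | 0.30 M | 6.5 mM | 1.7 mM | run made earlier |  |
| eta | 0.50 M | 0.50 M | 0.30 M | 6.5 mM | 0.85 mM | run made earlier |  |
| west | 0.50 M | 0.50 M | 0.300 M | 6.5 mM | 1.7 mM | a closed flask charged with all of it at once and left for 8.0 h | 8.0 h |
| north-west | 0.50 M | 0.50 M | 0.300 M | 6.5 mM | 1.7 mM | plug flow through a tube for 8.0 h, no back-mixing | 8.0 h |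
| south | 0.50 M | 0.50 M | 0.300 M | 6.5 mM | 1.7 mM | one stirred flow tank at steady state, fed with the mixture as stated, mean residence time 80.0 h |  |
| east | 0.50 M | 0.50 M | 0.300 M | 6.5 mM | 1.7 mM | one stirred flow tank at steady state, fed with the mixture as stated, mean residence time 8.0 h |  |

| run | time / h | left-handed product / % |
|---|---|---|
| gamma | 0.417 | 8.8 |
| gamma | 0.833 | 12.5 |
| gamma | 2.00 | 16.7 |
| gamma | 5.00 | 18.6 |
| eta | 0.667 | 12.1 |
| eta | 1.33 | 15.9 |
| eta | 2.00 | 17.4 |
| eta | 2.50 | 17.9 |

(each reading ± 0.3 percentage points)

- free catalyst is single-handed; left-handed substrate and right-handed substrate are mirror images of each other, charged as a racemate, each of them at the stated concentration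
- the stated concentrations are those of everything mixed, before any reaction; amounts are the same in each set-up
- the earlier runs were read with a standard deviation of 0.3 percentage points
- the earlier runs were made in a closed, stirred flask

1. the set-up with the highest amount of left-handed product at the outlet or at the end, in percent of the left-handed substrate and right-handed substrate together put in ("none" if the first two lie within 2 percentage points) (west / north-west / south / east / none)
2. amount of left-handed product at the outlet or at the end, in percent of the left-handed substrate and right-handed substrate together put in, west
3. amount of left-handed product at the outlet or at the end, in percent of the left-handed substrate and right-handed substrate together put in, north-west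
4. amount of left-handed product at the outlet or at the end, in percent of the left-handed substrate and right-handed substrate together put in, south
5. amount of left-handed product at the outlet or at the end, in percent of the left-handed substrate and right-handed substrate together put in, east

- In the first instants the impurity meets the free catalyst. Eta, with half of gamma's impurity, reads 12.1 % at 0.667 h, while gamma needs 0.833 h to read 12.5 %. I take this as a mole-for-mole loss, so gamma keeps 0.738 of its free catalyst and eta 0.869. Gamma's speed then carries over to the four set-ups.
- In the middle the partner is the limiting reagent, at 30.0 % of the substrates together. I assume each product takes one partner. Gamma's last reading, 18.6 %, then gives the left-handed product a share of 0.620 of the partner, as a reading.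
- My clock is the partner half-life, the time in which the left-handed product covers half of its remaining way to that plateau: 0.451 h, from gamma's first reading.
- At the plateau the substrates together stand at 70.0 % of their charge, so I slow the clock by that factor. Even slowed, 8.0 h in west takes the partner down 3.74 powers of ten. West and the tube north-west, which has no back-mixing, therefore both end at 18.6 % by my reckoning, and my answer is none.
- A tank works at its outlet state, so the fraction of partner left unused is one over one plus slowed rate times residence time. East, whose residence time equals the flask's time, leaves 0.104, and south leaves 0.0115. That makes 16.7 % for east and 18.4 % for south.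
- The forecast says 18.8 % for west, 18.8 % for north-west, 18 % for south and 16.4 % for east, and “The top two tie, so none.”; it stands above my figure for the flask and below mine for the tanks.
- The flask gives 18.1 % in west, 18.1 % in north-west, 17.5 % in south and 16.1 % in east, so the answer is none.

    partner + free catalyst + left-handed substrate → free catalyst + left-handed product (k = 0.120 L² mol⁻² s⁻¹)
    partner + free catalyst + right-handed substrate → free catalyst + right-handed product (k = 0.0720 L² mol⁻² s⁻¹)
    free catalyst + impurity → spent catalyst (k = 8.20 L mol⁻¹ s⁻¹)

- East's outlet holds 33.9 % left-handed and 38.9 % right-handed substrate, so 27.2 % of the charge became product, leaving 0.0952 of the partner unused against my 0.104.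
- Now I run the same clock on east at 3 times its residence time. The unused fraction falls to 0.0373, and scaling east's 16.1 % by the partner consumed gives 17.3 %. That tank gives 17.1 %.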